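The 14-membered carbocycle (C1–C14; C15 is the lactone carbonyl on C10) is cut at C5–C6 and C7–C8. C7 carries the isopropyl group, C8 and the C4–C7 diene, so C6/C7 can come from 3-methylbut-1-yne. Syn-carbocupration with a C8–C15 alkylcopper, then zinc/palladium coupling with an E-alkenyl iodide, joins three fragments in one flask and fixes the ring-cis C6=C7 olefin (C5 cis to C8). The iodide precursor is an acetonide holding both stereocentres (C1, C14) and a silyl-protected C11 alcohol. The carbocycle is then closed at C10=C11 by a Z-selective Horner–Wadsworth–Emmons reaction, and the seven-membered lactone is closed last.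

Key step: step 10

Remarks
- Atom numbers refer to the target: carbocycle C1 (CH–OAc), C2, C3, C4 (methyl), C5, C6, C7 (isopropyl), C8, C9, C10, C11, C12, C13, C14 (methyl, lactone oxygen); C15 is the lactone carbonyl on C10. The target is (1R,14S), 4E, 6E (C5 cis to C8), with C15 cis to C12 across C10=C11.
- Assumption: the D-fructose-derived Shi ketone delivers oxygen to the face of an E-trisubstituted alkene that gives the (R,R)-epoxide, as is general for this catalyst; if the facial sense were the opposite, the enantiomeric ketone would be used.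
- Compounds 4 and 5 are racemic and 25–28 are C10 epimer mixtures; these centres are destroyed later.
- C11–O is carried as a TBDPS ether, released by fluoride, because an oxidatively cleaved benzyl-type ether would expose the electron-rich C4–C7 diene to the oxidant. The alkyne is made first so that no ketone is present when the C11 aldehyde is reduced.

Step 1
Reactants: 1 geranylacetone [(E)-6,10-dimethylundeca-5,9-dien-2-one]
Product: 3 (E)-6,10-dimethylundeca-5,9-dien-1-yne, via enol phosphate 2 (not isolated)
Conditions: LiN(iPr)2 (1.1 equiv), THF, −78 °C; ClP(O)(OEt)2, −78 °C → rt; then LiN(iPr)2 (2.3 equiv), THF, −78 °C → rt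
Reagents that add atoms: none
Why: Methyl ketone-to-alkyne conversion by enol phosphate formation and elimination: kinetic deprotonation at the methyl group gives the terminal enol phosphate, and excess amide base eliminates diethyl phosphate to the terminal alkyne while both alkenes are untouched.

Step 2
Reactants: 3 (E)-6,10-dimethylundeca-5,9-dien-1-yne
Product: 5 rac-2,2-dimethyl-3-[(E)-3-methyloct-3-en-7-yn-1-yl]oxirane, via bromohydrin 4 (not isolated)
Conditions: NBS (1.05 equiv), THF/H2O, 0 °C; then K2CO3, MeOH, rt
Reagents that add atoms: water, O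
Why: Terminal-selective bromohydrin formation and base-induced epoxide closure: in aqueous THF NBS attacks the terminal trisubstituted alkene of the prenyl chain in preference to the internal one, the alkyne is inert, and the epoxide configuration is irrelevant because it is cleaved next.

Step 3
Reactants: 5 rac-2,2-dimethyl-3-[(E)-3-methyloct-3-en-7-yn-1-yl]oxirane
Product: 7 (E)-4-methylnon-4-en-8-yn-1-ol, via aldehyde 6 (not isolated)
Conditions: H5IO6 (1.2 equiv), Et2O/THF, 0 °C; filtration; then NaBH4, MeOH, 0 °C
Reagents that add atoms: none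
Why: Periodic acid cleavage of the epoxide (hydrolysis to the glycol and C–C cleavage with loss of acetone) followed by borohydride reduction gives the C11 alcohol; the trisubstituted alkene and the alkyne do not react.

Step 4
Reactants: 7 (E)-4-methylnon-4-en-8-yn-1-ol
Product: 8 tert-butyl{[(E)-4-methylnon-4-en-8-yn-1-yl]oxy}diphenylsilane
Conditions: TBDPSCl, imidazole, DMF, rt
Reagents that add atoms: tert-butyl(chloro)diphenylsilane, CC(C)(C)[Si](Cl)(c1ccccc1)c1ccccc1
Why: Silylation of a primary alcohol; the TBDPS ether is chosen to survive aqueous acid, organoaluminium and organocopper reagents and the later selective removal of a TBS ether.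

Step 5
Reactants: 8 tert-butyl{[(E)-4-methylnon-4-en-8-yn-1-yl]oxy}diphenylsilane
Product: 9 tert-butyl{3-[(2R,3R)-3-(but-3-yn-1-yl)-2-methyloxiran-2-yl]propoxy}diphenylsilane
Conditions: D-fructose-derived Shi ketone (0.3 equiv), KHSO5 (as Oxone, 2KHSO5·KHSO4·K2SO4), K2CO3, Bu4NHSO4, Na2B4O7 buffer, MeCN/dimethoxymethane, 0 °C
Reagents that add atoms: potassium peroxymonosulfate, [K+].[O-]S(=O)(=O)OO
Why: Shi asymmetric epoxidation: the dioxirane of the chiral ketone epoxidises the E-trisubstituted alkene through a spiro transition state on the face that gives the (2R,3R)-epoxide, which sets C1 (R) and, provisionally, C14 (R); the alkyne is inert to the dioxirane.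

Step 6
Reactants: 9 tert-butyl{3-[(2R,3R)-3-(but-3-yn-1-yl)-2-methyloxiran-2-yl]propoxy}diphenylsilane
Product: 10 (4S,5R)-1-[(tert-butyldiphenylsilyl)oxy]-4-methylnon-8-yne-4,5-diol
Conditions: HClO4 (cat., aq.), THF/H2O, 0 °C → rt
Reagents that add atoms: water, O
Why: Acid-catalysed epoxide hydrolysis: water opens the protonated epoxide at the tertiary carbon C14 with inversion while the C1–O bond is kept, which turns the (1R,14R)-epoxide into the anti diol with the (1R,14S) configuration of the target.

Step 7
Reactants: 10 (4S,5R)-1-[(tert-butyldiphenylsilyl)oxy]-4-methylnon-8-yne-4,5-diol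
Product: 11 {3-[(4S,5R)-5-(but-3-yn-1-yl)-2,2,4-trimethyl-1,3-dioxolan-4-yl]propoxy}(tert-butyl)diphenylsilane
Conditions: Me2C(OMe)2, PPTS (cat.), CH2Cl2, rt
Reagents that add atoms: 2,2-dimethoxypropane, COC(C)(C)OC
Why: Acetonide formation by acid-catalysed transketalisation ties both hydroxyls into a dioxolane that is inert to the organometallic steps; no stereocentre is touched.

Step 8
Reactants: 11 {3-[(4S,5R)-5-(but-3-yn-1-yl)-2,2,4-trimethyl-1,3-dioxolan-4-yl]propoxy}(tert-butyl)diphenylsilane
Product: 13 tert-butyl{3-[(4S,5R)-5-[(E)-4-iodo-3-methylbut-3-en-1-yl]-2,2,4-trimethyl-1,3-dioxolan-4-yl]propoxy}diphenylsilane, via alkenylalane 12 (not isolated)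
Conditions: AlMe3 (2.5 equiv), Cp2ZrCl2 (0.25 equiv), CH2Cl2, 0 °C → rt; then I2, THF, −30 → 0 °C
Reagents that add atoms: trimethylaluminium, C[Al](C)C; iodine, II
Why: Zirconium-catalysed methylalumination (Negishi carboalumination) adds Me–Al syn across the terminal alkyne with aluminium on the terminal carbon, and iodinolysis of the C–Al bond with retention gives the E-alkenyl iodide (C4 methyl, C5 iodide).

Step 9
Reactants: 14 (4-bromobutoxy)(tert-butyl)dimethylsilane
Product: 15 4-(tert-butyldimethylsilyloxy)butylmagnesium bromide (Et2O solution, titrated)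
Conditions: Mg turnings, I2 (crystal), Et2O, reflux
Reagents that add atoms: magnesium, [Mg]
Why: Grignard formation by magnesium insertion into the primary C–Br bond; the silyl ether is inert and Et2O is the solvent needed for the carbocupration.

Step 10
Reactants: 15 4-(tert-butyldimethylsilyloxy)butylmagnesium bromide; 16 3-methylbut-1-yne; 13 E-alkenyl iodide acetonide
Product: 20 open-chain C1–C15 diene bearing C15–OTBS/C11–OTBDPS/1,14-acetonide [(4E,6E), C5 cis to C8, (1R,14S)], via alkylcopper 17 (not isolated), via alkenylcopper 18 (not isolated), via alkenylzinc bromide 19 (not isolated)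
Conditions: 15 (2.2 equiv), CuBr·SMe2 (2.2 equiv), Et2O/Me2S, −45 °C; 16 (4 equiv), −25 °C, 16 h; then ZnBr2 (2.2 equiv) in THF, Pd(PPh3)4 (5 mol %), 13 (1 equiv), −20 °C → rt
Reagents that add atoms: none
Why: Transmetalation of 15 with CuBr·SMe2 gives the alkylcopper 17, which adds across the terminal alkyne through a four-centre syn transition state, copper going to the terminal carbon C6 and the alkyl group to C7 (C7–C8 bond), so that C8 and the metal are cis in 18. Exchange to zinc with ZnBr2 and zerovalent-palladium-catalysed alkenyl–alkenyl coupling (oxidative addition of 13, transmetalation, reductive elimination; C5–C6 bond) go with retention at both sp2 carbons, giving C5 cis to C8 and C3 trans to C6. The closest known reaction type is the Normant syn-carbocupration of 1-alkynes by alkylcopper–magnesium halide reagents in Et2O followed by ZnBr2-mediated, palladium-catalysed coupling of the alkenylmetal with an alkenyl iodide (Negishi-type coupling). No ring is closed and no stereocentre is made; the two stereocentres of 13 are spectators. The step needs regioselectivity (secured by the terminal alkyne, whose isopropyl group also steers copper to C6), syn stereoselectivity (inherent in the concerted addition) and chemoselectivity (silyl ethers and the acetonide are inert to organocopper and organozinc reagents); because the α-branched alkyne adds slowly it is used in excess and given time before the iodide is introduced.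

Step 11
Reactants: 20 open-chain diene bearing C15–OTBS/C11–OTBDPS/1,14-acetonide
Product: 21 C15 alcohol (C15–OH; C11–OTBDPS and 1,14-acetonide kept)
Conditions: HF·pyridine, pyridine, THF, 0 °C
Reagents that add atoms: none
Why: Selective desilylation: a primary TBS ether is cleaved by buffered HF·pyridine far faster than a primary TBDPS ether, and the acetonide and the diene are stable to the buffered reagent.

Step 12
Reactants: 21 C15 alcohol
Product: 23 C15 carboxylic acid, via C15 aldehyde 22 (not isolated)
Conditions: TEMPO (0.2 equiv), PhI(OAc)2 (2.5 equiv), MeCN/H2O, rt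
Reagents that add atoms: water, O
Why: Oxoammonium (TEMPO/PhI(OAc)2) oxidation of the primary alcohol through the aldehyde and its hydrate to the acid; the conditions are mild enough for the diene, the acetonide and the silyl ether.

Step 13
Reactants: 23 C15 carboxylic acid
Product: 24 C15 allyl ester
Conditions: allyl bromide, Cs2CO3, DMF, rt
Reagents that add atoms: allyl bromide, C=CCBr
Why: Carboxylate O-alkylation (SN2 on allyl bromide) gives an ester that can later be removed under neutral zerovalent-palladium conditions in the presence of an acetate.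

Step 14
Reactants: 24 C15 allyl ester
Product: 26 C10 diphenyl phosphonate (allyl 2-(diphenoxyphosphoryl) ester; C10 epimers), via phosphonite 25 (not isolated)
Conditions: LiN(iPr)2 (1.2 equiv), THF, −78 °C; (PhO)2PCl (1.3 equiv), −78 → 0 °C; then t-BuOOH, 0 °C
Reagents that add atoms: diphenyl phosphorochloridite, ClP(Oc1ccccc1)Oc1ccccc1; tert-butyl hydroperoxide, CC(C)(C)OO
Why: C-phosphinylation of the lithium ester enolate by a trivalent phosphorus chloride (which attacks enolate carbon, where chlorophosphates tend to attack oxygen) followed by oxidation of the phosphonite gives the diaryl phosphonate needed for a Z-selective Horner–Wadsworth–Emmons reaction; the new C10 centre is of no consequence.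

Step 15
Reactants: 26 C10 diphenyl phosphonate
Product: 27 C11 alcohol (phosphonate, allyl ester and acetonide kept)
Conditions: HF·pyridine, THF, 0 °C → rt
Reagents that add atoms: none
Why: Fluoride-mediated desilylation under acidic, non-basic conditions removes the TBDPS ether without attacking the aryl phosphonate or the allyl ester.

Step 16
Reactants: 27 C11 alcohol
Product: 28 C11 aldehyde
Conditions: Dess–Martin periodinane, NaHCO3, CH2Cl2, 0 °C → rt
Reagents that add atoms: none
Why: Dess–Martin oxidation of the primary alcohol to the aldehyde under buffered conditions that leave the acidic phosphonate and the diene untouched.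

Step 17
Reactants: 28 C11 aldehyde
Product: 29 14-membered carbocyclic allyl ester [C10=C11 with C15 cis to C12 (10Z), (4E,6E), 1,14-acetonide, (1R,14S)]
Conditions: NaH (1.5 equiv), THF, 0 °C → rt, slow addition of 28 (final 1 mM)
Reagents that add atoms: none
Why: Intramolecular Horner–Wadsworth–Emmons reaction at high dilution: the diaryl phosphonate makes collapse of the kinetically formed adduct fast, which places the ester carbon C15 cis to C12, and this is also the arrangement in which C9 and C12 are trans within the new 14-membered ring, so reagent and ring favour the same isomer.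

Step 18
Reactants: 29 14-membered carbocyclic allyl ester acetonide
Product: 30 1,14-diol allyl ester
Conditions: AcOH/H2O/THF (3:1:1), 45 °C
Reagents that add atoms: none
Why: Acid-catalysed acetonide hydrolysis in mild aqueous acetic acid frees the C1 and C14 hydroxyls without isomerising the diene or the enoate.

Step 19
Reactants: 30 1,14-diol allyl ester
Product: 31 C1 acetate (C14–OH free; allyl ester)
Conditions: Ac2O, pyridine, DMAP (cat.), CH2Cl2, 0 °C
Reagents that add atoms: acetic anhydride, CC(=O)OC(C)=O
Why: Selective acylation: the secondary C1–OH is acetylated while the tertiary C14–OH is too hindered to react at 0 °C, so the two hydroxyls are told apart before the lactone is closed.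

Step 20
Reactants: 31 C1 acetate allyl ester
Product: 32 C15 acid (C1–OAc, C14–OH)
Conditions: Pd(PPh3)4 (5 mol %), morpholine, THF, rt
Reagents that add atoms: none
Why: Zerovalent-palladium-catalysed deallylation (π-allyl formation and capture by morpholine) frees the acid under neutral conditions that spare the acetate.

Step 21
Reactants: 32 C15 acid
Product: 34 target CNP0291129.1, via mixed anhydride 33 (not isolated)
Conditions: 2,4,6-Cl3C6H2COCl, Et3N, THF, rt; then DMAP, toluene, 80 °C, high dilution
Reagents that add atoms: none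
Why: Yamaguchi lactonisation: the mixed trichlorobenzoic anhydride is attacked, with DMAP catalysis, by the only free hydroxyl (tertiary C14–OH), which the Z-enoate holds within reach, closing the seven-membered lactone without breaking the C14–O bond, so both stereocentres are kept.

Compound list
1 | geranylacetone, (E)-6,10-dimethylundeca-5,9-dien-2-one | CC(=O)CC/C=C(\C)CCC=C(C)C | starting material
2 | diethyl (E)-6,10-dimethylundeca-1,5,9-trien-2-yl phosphate | C=C(OP(=O)(OCC)OCC)CC/C=C(\C)CCC=C(C)C | intermediate
3 | (E)-6,10-dimethylundeca-5,9-dien-1-yne | C#CCC/C=C(\C)CCC=C(C)C | intermediate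
4 | rac-(E)-3-bromo-2,6-dimethylundec-6-en-10-yn-2-ol | C#CCC/C=C(\C)CCC(Br)C(C)(C)O | intermediate
5 | rac-2,2-dimethyl-3-[(E)-3-methyloct-3-en-7-yn-1-yl]oxirane | C#CCC/C=C(\C)CCC1OC1(C)C | intermediate
6 | (E)-4-methylnon-4-en-8-ynal | C#CCC/C=C(\C)CCC=O | intermediate
7 | (E)-4-methylnon-4-en-8-yn-1-ol | C#CCC/C=C(\C)CCCO | intermediate
8 | tert-butyl{[(E)-4-methylnon-4-en-8-yn-1-yl]oxy}diphenylsilane | C#CCC/C=C(\C)CCCO[Si](c1ccccc1)(c2ccccc2)C(C)(C)C | intermediate
9 | tert-butyl{3-[(2R,3R)-3-(but-3-yn-1-yl)-2-methyloxiran-2-yl]propoxy}diphenylsilane | C#CCC[C@H]1O[C@]1(C)CCCO[Si](c2ccccc2)(c3ccccc3)C(C)(C)C | intermediate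
10 | (4S,5R)-1-[(tert-butyldiphenylsilyl)oxy]-4-methylnon-8-yne-4,5-diol | C#CCC[C@@H](O)[C@@](C)(O)CCCO[Si](c1ccccc1)(c2ccccc2)C(C)(C)C | intermediate
11 | {3-[(4S,5R)-5-(but-3-yn-1-yl)-2,2,4-trimethyl-1,3-dioxolan-4-yl]propoxy}(tert-butyl)diphenylsilane | C#CCC[C@H]1OC(C)(C)O[C@@]1(C)CCCO[Si](c2ccccc2)(c3ccccc3)C(C)(C)C | intermediate
12 | (E)-alkenyl(dimethyl)alane from 11 (AlMe2 on C5, methyl on C4) | C[Al](C)/C=C(C)/CC[C@H]1OC(C)(C)O[C@@]1(C)CCCO[Si](c2ccccc2)(c3ccccc3)C(C)(C)C | intermediate
13 | tert-butyl{3-[(4S,5R)-5-[(E)-4-iodo-3-methylbut-3-en-1-yl]-2,2,4-trimethyl-1,3-dioxolan-4-yl]propoxy}diphenylsilane | I/C=C(C)/CC[C@H]1OC(C)(C)O[C@@]1(C)CCCO[Si](c2ccccc2)(c3ccccc3)C(C)(C)C | intermediate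
14 | (4-bromobutoxy)(tert-butyl)dimethylsilane | CC(C)(C)[Si](C)(C)OCCCCBr | starting material
15 | 4-(tert-butyldimethylsilyloxy)butylmagnesium bromide | CC(C)(C)[Si](C)(C)OCCCC[Mg]Br | intermediate
16 | 3-methylbut-1-yne | CC(C)C#C | starting material
17 | [4-(tert-butyldimethylsilyloxy)butyl]copper | CC(C)(C)[Si](C)(C)OCCCC[Cu] | intermediate
18 | [(E)-6-(tert-butyldimethylsilyloxy)-2-(propan-2-yl)hex-1-en-1-yl]copper (copper cis to C8) | CC(C)(C)[Si](C)(C)OCCCC/C(C(C)C)=C\[Cu] | intermediate
19 | [(E)-6-(tert-butyldimethylsilyloxy)-2-(propan-2-yl)hex-1-en-1-yl]zinc bromide | CC(C)(C)[Si](C)(C)OCCCC/C(C(C)C)=C\[Zn]Br | intermediate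
20 | tert-butyl{3-[(4S,5R)-5-[(3E,5E)-10-(tert-butyldimethylsilyloxy)-3-methyl-6-(propan-2-yl)deca-3,5-dien-1-yl]-2,2,4-trimethyl-1,3-dioxolan-4-yl]propoxy}diphenylsilane | CC(C)(C)[Si](C)(C)OCCCC/C(C(C)C)=C\C=C(C)\CC[C@H]1OC(C)(C)O[C@@]1(C)CCCO[Si](c2ccccc2)(c3ccccc3)C(C)(C)C | intermediate
21 | (5E,7E)-10-[(4R,5S)-5-{3-[(tert-butyldiphenylsilyl)oxy]propyl}-2,2,5-trimethyl-1,3-dioxolan-4-yl]-8-methyl-5-(propan-2-yl)deca-5,7-dien-1-ol | OCCCC/C(C(C)C)=C\C=C(C)\CC[C@H]1OC(C)(C)O[C@@]1(C)CCCO[Si](c2ccccc2)(c3ccccc3)C(C)(C)C | intermediate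
22 | corresponding deca-5,7-dienal (C15 aldehyde) | O=CCCC/C(C(C)C)=C\C=C(C)\CC[C@H]1OC(C)(C)O[C@@]1(C)CCCO[Si](c2ccccc2)(c3ccccc3)C(C)(C)C | intermediate
23 | corresponding deca-5,7-dienoic acid (C15 acid) | OC(=O)CCC/C(C(C)C)=C\C=C(C)\CC[C@H]1OC(C)(C)O[C@@]1(C)CCCO[Si](c2ccccc2)(c3ccccc3)C(C)(C)C | intermediate
24 | prop-2-en-1-yl ester of 23 | C=CCOC(=O)CCC/C(C(C)C)=C\C=C(C)\CC[C@H]1OC(C)(C)O[C@@]1(C)CCCO[Si](c2ccccc2)(c3ccccc3)C(C)(C)C | intermediate
25 | allyl ester 24 bearing a diphenoxyphosphanyl group on C10 (epimers) | C=CCOC(=O)C(CC/C(C(C)C)=C\C=C(C)\CC[C@H]1OC(C)(C)O[C@@]1(C)CCCO[Si](c2ccccc2)(c3ccccc3)C(C)(C)C)P(Oc4ccccc4)Oc5ccccc5 | intermediate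
26 | allyl ester 24 bearing a diphenoxyphosphoryl group on C10 (epimers) | C=CCOC(=O)C(CC/C(C(C)C)=C\C=C(C)\CC[C@H]1OC(C)(C)O[C@@]1(C)CCCO[Si](c2ccccc2)(c3ccccc3)C(C)(C)C)P(=O)(Oc4ccccc4)Oc5ccccc5 | intermediate
27 | phosphonate 26 with free C11–OH | C=CCOC(=O)C(CC/C(C(C)C)=C\C=C(C)\CC[C@H]1OC(C)(C)O[C@@]1(C)CCCO)P(=O)(Oc2ccccc2)Oc3ccccc3 | intermediate
28 | phosphonate with C11 aldehyde | C=CCOC(=O)C(CC/C(C(C)C)=C\C=C(C)\CC[C@H]1OC(C)(C)O[C@@]1(C)CCC=O)P(=O)(Oc2ccccc2)Oc3ccccc3 | intermediate
29 | allyl ester of the 14-membered carbocyclic acid: C1–C14 ring, CO2allyl (C15) on C10, (4E,6E)-diene, C10=C11 with C15 cis to C12 (10Z), 1,14-O-isopropylidene, (1R,14S) | C=CCOC(=O)/C1=C\CC[C@]2(C)OC(C)(C)O[C@@H]2CC/C(C)=C/C=C(/C(C)C)CC1 | intermediate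
30 | (1R,14S)-1,14-diol allyl ester (29 without the acetonide) | C=CCOC(=O)/C1=C\CC[C@](C)(O)[C@H](O)CC/C(C)=C/C=C(/C(C)C)CC1 | intermediate
31 | (1R,14S)-1-acetoxy-14-hydroxy allyl ester | C=CCOC(=O)/C1=C\CC[C@](C)(O)[C@H](OC(C)=O)CC/C(C)=C/C=C(/C(C)C)CC1 | intermediate
32 | (1R,14S)-1-acetoxy-14-hydroxy C15 acid | OC(=O)/C1=C\CC[C@](C)(O)[C@H](OC(C)=O)CC/C(C)=C/C=C(/C(C)C)CC1 | intermediate
33 | mixed anhydride of 32 with 2,4,6-trichlorobenzoic acid | O=C(OC(=O)/C1=C\CC[C@](C)(O)[C@H](OC(C)=O)CC/C(C)=C/C=C(/C(C)C)CC1)c2c(Cl)cc(Cl)cc2Cl | intermediate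
34 | CNP0291129.1: (1R,14S)-1-acetoxy 14-membered carbocycle, (4E,6E)-diene with 4-methyl and 7-isopropyl, C10=C11 inside a seven-membered lactone (C15=O on C10, ring oxygen on C14, 14-methyl) | CC(=O)O[C@@H]1CC/C(C)=C/C=C(/C(C)C)CCC2=CCC[C@]1(C)OC2=O | target

Total step count: 21 (8 steps to iodide 13, 1 step to Grignard reagent 15, the key step, 11 steps from 20 to 34).
Longest linear sequence: 20 steps (steps 1–8 and 10–21).

Steps most likely to fail

Step 10. The α-branched alkyne may add too slowly, so that unreacted or thermally decaying alkylcopper is still present when the iodide arrives; alkyl transfer, protonolysis or homocoupling would then compete with the alkenyl–alkenyl coupling and consume the valuable iodide. The fallback sets out from 15, 16 and 13 and comes back at 20. The carbocupration is run as in step 10, but the alkenylcopper 18 is quenched with iodine to give the alkenyl iodide (E)-tert-butyl{[5-(iodomethylidene)-6-methylheptyl]oxy}dimethylsilane F1, which can be made in quantity and purified. Iodide 13 is converted by iodine–lithium exchange (t-BuLi, Et2O, −78 °C) and trapping with 2-isopropoxy-4,4,5,5-tetramethyl-1,3,2-dioxaborolane into the E-alkenyl pinacol boronate of 13 (iodine replaced by the 4,4,5,5-tetramethyl-1,3,2-dioxaborolan-2-yl group) F2. Suzuki–Miyaura coupling of F1 with F2 (Pd(PPh3)4, aqueous K3PO4, THF, 50 °C) then forms the C5–C6 bond with retention at both alkenes and gives 20.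

Step 14. The enolate may attack the phosphorus reagent unproductively: displacement of an aryloxy group by a second enolate or by the amide base, or proton exchange between enolate and product, would leave little C-phosphinylated ester. The fallback sets out from 24 and comes back at 26. The lithium enolate of 24 (LiN(iPr)2, THF, −78 °C) is brominated with CBr4 to the allyl 2-bromo ester (bromine on C10, both epimers) F3. Displacement of bromide by diphenyl phosphite with Et3N (Michaelis–Becker reaction, MeCN, rt to 40 °C) then gives 26; here phosphorus is the nucleophile and C10 the electrophile, the reverse of step 14.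

Step 21. Acylation of the hindered tertiary hydroxyl may be slow, so that isomerisation of the activated Z-enoate, oligomerisation or acetyl migration from C1 takes over. The fallback sets out from 30 and comes back at 34. The diol ester 30 is deallylated (Pd(PPh3)4, morpholine, THF) to the 1,14-dihydroxy C15 acid F4. Lactonisation with 2-methyl-6-nitrobenzoic anhydride and DMAP at high dilution, without the neighbouring acetate and relying on the kinetic preference for seven- over eight-membered ring closure, gives the C1-hydroxy seven-membered lactone (deacetyl target) F5. Acetylation of the secondary hydroxyl (Ac2O, pyridine) gives 34.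

Further compounds
F1 | step 10 | (E)-tert-butyl{[5-(iodomethylidene)-6-methylheptyl]oxy}dimethylsilane | CC(C)(C)[Si](C)(C)OCCCC/C(C(C)C)=C\I
F2 | step 10 | tert-butyl{3-[(4S,5R)-2,2,4-trimethyl-5-[(E)-3-methyl-4-(4,4,5,5-tetramethyl-1,3,2-dioxaborolan-2-yl)but-3-en-1-yl]-1,3-dioxolan-4-yl]propoxy}diphenylsilane | CC1(C)OB(/C=C(C)/CC[C@H]2OC(C)(C)O[C@@]2(C)CCCO[Si](c3ccccc3)(c4ccccc4)C(C)(C)C)OC1(C)C
F3 | step 14 | allyl 2-bromo ester derived from 24 (bromine on C10, epimers) | C=CCOC(=O)C(Br)CC/C(C(C)C)=C\C=C(C)\CC[C@H]1OC(C)(C)O[C@@]1(C)CCCO[Si](c2ccccc2)(c3ccccc3)C(C)(C)C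
F4 | step 21 | (1R,14S)-1,14-dihydroxy C15 acid of the 14-membered carbocycle | OC(=O)/C1=C\CC[C@](C)(O)[C@H](O)CC/C(C)=C/C=C(/C(C)C)CC1
F5 | step 21 | (1R,14S)-1-hydroxy seven-membered lactone (deacetyl target) | O[C@@H]1CC/C(C)=C/C=C(/C(C)C)CCC2=CCC[C@]1(C)OC2=O
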